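## Retrosynthetic overview

1. The target is reached by a last-step epoxidation of the 4,5-alkene of the 7,10-epoxy keto lactone (oxirane formed last).
2. The 7,10-oxolane comes from the key transannular C–O bond formation: the C10 hydroxyl of a ketol attacks C7 of a 13-bromo butenolide (SN2'), setting C7. The ketol comes from ketohydroxylation of the 1(10)-alkene.
3. The ten-membered carbocycle and the γ-lactone are formed together, first, by a chromium-mediated reductive C6–C7 macrocyclisation of an acyclic keto-enal.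
4. The keto-enal comes from a farnesol-derived C12 hydroxy-aldehyde (C1–C10, C14, C15) and methyl propiolate (C11–C13), after an enantioselective C8–O bond formation that installs the tiglate directly.
5. Ring order: carbocycle + lactone (step 7), then oxolane (step 9), then oxirane (step 10).

Assumption: germacrane numbering (C1–C15; lactone carbonyl C12, exocyclic methylene C13) is used for all macrocycles, and the target is read from the SMILES as 4R,5R,6R,7S,8S,10R.

## Route

Step 1
Reactants: 1 (2E,6E)-farnesol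
Product: 3 (2E,6E)-10,11-epoxyfarnesol (racemic at the oxirane CH), via bromohydrin 2 (not isolated)
Conditions: NBS, THF/H2O, 0 °C; then K2CO3, MeOH, rt
Reagents that add atoms: water (O)
Why: Bromohydrin formation is selective for the terminal trisubstituted alkene in aqueous THF (van Tamelen conditions) and base closes the oxirane by intramolecular Williamson substitution; the new stereocentre is racemic and is excised in step 2.

Step 2
Reactants: 3 (2E,6E)-10,11-epoxyfarnesol
Product: 4 (4E,8E)-10-hydroxy-4,8-dimethyldeca-4,8-dienal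
Conditions: H5IO6, THF/Et2O, 0 °C
Reagents that add atoms: none
Why: Periodic acid hydrolyses the epoxide to the glycol and cleaves it (Malaprade oxidation), releasing acetone and the C12 aldehyde without touching the allylic alcohol or the two E-alkenes.

Step 3
Reactants: 5 tigloyl chloride (2 equiv)
Product: 6 bis[(E)-2-methylbut-2-enoyl] peroxide
Conditions: 30% aq H2O2 (0.5 equiv), NaOH, Et2O/H2O, 0 °C
Reagents that add atoms: hydrogen peroxide (OO); tigloyl chloride, the second molecule of 5 (C/C=C(\C)C(=O)Cl)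
Why: Schotten–Baumann acylation of hydrogen peroxide at both oxygen atoms, one acid chloride molecule per oxygen, gives the symmetrical diacyl peroxide.

Step 4
Reactants: 4 (4E,8E)-10-hydroxy-4,8-dimethyldeca-4,8-dienal; 6 bis[(E)-2-methylbut-2-enoyl] peroxide
Product: 7 (2S,4E,8E)-10-hydroxy-4,8-dimethyl-1-oxodeca-4,8-dien-2-yl (E)-2-methylbut-2-enoate
Conditions: (S)-2-(triphenylmethyl)pyrrolidine (10 mol%), hydroquinone (10 mol%), THF, 0 °C; used crude
Reagents that add atoms: none
Why: Proposed new method: enamine-mediated α-acyloxylation in which the E-enamine of 4 attacks the O–O bond of 6 on the face opposite the trityl group, forming the C8–O bond with S configuration and installing the tiglate in one step; the closest known reaction is the organocatalytic α-benzoyloxylation of aldehydes with dibenzoyl peroxide, of which this is the untested tigloyl variant.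

Step 5
Reactants: 7 (2S,4E,8E)-10-hydroxy-4,8-dimethyl-1-oxodeca-4,8-dien-2-yl (E)-2-methylbut-2-enoate; 8 methyl propiolate
Product: 10 methyl (4S,6E,10E)-3,12-dihydroxy-6,10-dimethyl-2-methylidene-4-(tigloyloxy)dodeca-6,10-dienoate as a C3 epimer mixture, via vinylalane 9 (not isolated)
Conditions: 8, iBu2AlH, NMO, THF, 0 °C; then 7 (3 equiv of 9 per 7), 0 °C → rt; aq potassium sodium tartrate work-up
Reagents that add atoms: none
Why: Hydroalumination of the propiolate gives the α-(methoxycarbonyl)vinylalane 9, which adds to the aldehyde (vinylalumination, a base-free route to Baylis–Hillman adducts) so that C8 is not epimerised; the new C7 carbinol forms as a mixture that is oxidised in step 6.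

Step 6
Reactants: 10 methyl (4S,6E,10E)-3,12-dihydroxy-6,10-dimethyl-2-methylidene-4-(tigloyloxy)dodeca-6,10-dienoate
Product: 11 methyl (4S,6E,10E)-6,10-dimethyl-2-methylidene-4-(tigloyloxy)-3,12-dioxododeca-6,10-dienoate
Conditions: Dess–Martin periodinane (3 equiv), NaHCO3, CH2Cl2, 0 °C → rt; used crude at once
Reagents that add atoms: none
Why: Dess–Martin oxidation converts the allylic C7 carbinol into the 2-methylene-3-oxo ester and the primary allylic alcohol into the E-enal in one buffered, non-epimerising operation.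

Step 7
Reactants: 11 methyl (4S,6E,10E)-6,10-dimethyl-2-methylidene-4-(tigloyloxy)-3,12-dioxododeca-6,10-dienoate
Product: 14 (6R,7S,8S)-7-hydroxy-8-tigloyloxygermacra-1(10)E,4E,11(13)-trien-12,6-olide, via allylchromium species 12 (not isolated), via silyl ether lactone 13 (not isolated)
Conditions: CrCl2 (6 equiv), Me3SiCl (3 equiv), DMF/THF, rt, syringe-pump addition to 2 mM; then 1 M HCl
Reagents that add atoms: none
Why: Proposed new method: an intramolecular version of the known bimolecular Takai cross-pinacol-type coupling of enones with aldehydes, in which divalent chromium and Me3SiCl reduce and O-silylate the doubly activated enone to γ-siloxyallylchromium 12, which adds through C7 to the enal in a chair, crown-like ten-membered transition state that keeps the C8 ester and the new C6 oxygen pseudo-equatorial (6R, cis to the C8 oxygen), after which the C6 alkoxide closes the γ-lactone onto the methyl ester and acid removes the silyl group; the closest known reactions are that bimolecular coupling and chromium-mediated Nozaki–Hiyama macrocyclic allylations with 2-(bromomethyl)acrylates, and the C7 configuration drawn is inconsequential because step 9 resets it.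

Step 8
Reactants: 14 (6R,7S,8S)-7-hydroxy-8-tigloyloxygermacra-1(10)E,4E,11(13)-trien-12,6-olide
Product: 15 (6R,7S,8S,10R)-7,10-dihydroxy-1-oxo-8-tigloyloxygermacra-4E,11(13)-dien-12,6-olide
Conditions: RuCl3 (1 mol%), 2KHSO5·KHSO4·K2SO4, NaHCO3, EtOAc/MeCN/H2O, rt, short reaction time
Reagents that add atoms: potassium peroxymonosulfate KHSO5, the active component of the triple salt ([K+].[O-]S(=O)(=O)OO)
Why: Plietker ketohydroxylation (RuO4 [3+2] addition, then oxidation of the secondary ruthenate) attacks the more electron-rich 1(10)-alkene, the 4,5-alkene being deactivated by the allylic lactone oxygen, from the outer face of the E-alkene in the crown conformer, giving the 10α-hydroxy (10R) ketol as in peripheral oxidations of costunolide-type germacranolides.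

Step 9
Reactants: 15 (6R,7S,8S,10R)-7,10-dihydroxy-1-oxo-8-tigloyloxygermacra-4E,11(13)-dien-12,6-olide
Product: 17 (6R,7S,8S,10R)-7,10-epoxy-1-oxo-8-tigloyloxygermacra-4E,11(13)-dien-12,6-olide, via allylic bromide 16 (not isolated)
Conditions: NBS/Me2S (premixed), CH2Cl2, −20 → 0 °C; then Ag2O, 4 Å MS, rt
Reagents that add atoms: none
Why: Corey–Kim bromination of the tertiary allylic alcohol with allylic transposition gives 13-bromo butenolide 16, and silver-assisted transannular SN2' etherification (5-exo oxa-Michael addition at C7 with loss of bromide) by the α-face C10 hydroxyl forms the C7–O bond, restores the exocyclic methylene and sets C7 as S because only the cis-bridged oxolane can form.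

Step 10
Reactants: 17 (6R,7S,8S,10R)-7,10-epoxy-1-oxo-8-tigloyloxygermacra-4E,11(13)-dien-12,6-olide
Product: 18 (4R,5R,6R,7S,8S,10R)-4,5:7,10-diepoxy-1-oxo-8-tigloyloxygermacr-11(13)-en-12,6-olide
Conditions: DMDO, acetone/CH2Cl2, 0 °C
Reagents that add atoms: dimethyldioxirane (CC1(C)OO1)
Why: Electrophilic epoxidation of the only electron-rich alkene from its outer face, in the conformer where H-6 eclipses the alkene (allylic 1,3-strain with the C4 methyl), gives the 4R,5R trans-epoxide with the same sense as the peripheral epoxidation of costunolide to parthenolide, while the dioxirane avoids Baeyer–Villiger oxidation of the ketone.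

## Compound list

1 | (2E,6E)-farnesol | CC(C)=CCC/C(C)=C/CC/C(C)=C/CO | starting material
2 | (2E,6E)-10-bromo-3,7,11-trimethyldodeca-2,6-diene-1,11-diol (racemic bromohydrin) | CC(C)(O)C(Br)CC/C(C)=C/CC/C(C)=C/CO | intermediate
3 | (2E,6E)-10,11-epoxyfarnesol (racemic at the oxirane CH) | CC1(C)OC1CC/C(C)=C/CC/C(C)=C/CO | intermediate
4 | (4E,8E)-10-hydroxy-4,8-dimethyldeca-4,8-dienal | O=CCC/C(C)=C/CC/C(C)=C/CO | intermediate
5 | tigloyl chloride, (E)-2-methylbut-2-enoyl chloride | C/C=C(\C)C(=O)Cl | starting material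
6 | bis[(E)-2-methylbut-2-enoyl] peroxide | C/C=C(\C)C(=O)OOC(=O)/C(C)=C/C | intermediate
7 | (2S,4E,8E)-10-hydroxy-4,8-dimethyl-1-oxodeca-4,8-dien-2-yl (E)-2-methylbut-2-enoate | O=C[C@@H](OC(=O)/C(C)=C/C)C/C(C)=C/CC/C(C)=C/CO | intermediate
8 | methyl propiolate | C#CC(=O)OC | starting material
9 | methyl 2-(diisobutylalumanyl)prop-2-enoate | C=C(C(=O)OC)[Al](CC(C)C)CC(C)C | intermediate
10 | methyl (4S,6E,10E)-3,12-dihydroxy-6,10-dimethyl-2-methylidene-4-[(E)-2-methylbut-2-enoyloxy]dodeca-6,10-dienoate (both C3 epimers) | C=C(C(=O)OC)C(O)[C@@H](OC(=O)/C(C)=C/C)C/C(C)=C/CC/C(C)=C/CO | intermediate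
11 | methyl (4S,6E,10E)-6,10-dimethyl-2-methylidene-4-[(E)-2-methylbut-2-enoyloxy]-3,12-dioxododeca-6,10-dienoate | C=C(C(=O)OC)C(=O)[C@@H](OC(=O)/C(C)=C/C)C/C(C)=C/CC/C(C)=C/C=O | intermediate
12 | allylchromium dichloride (trivalent chromium) derived from 11: Cr on C13, Me3SiO on C7 cis to CH2Cr across C7=C11, 8S | COC(=O)/C(C[Cr](Cl)Cl)=C(/O[Si](C)(C)C)[C@@H](OC(=O)/C(C)=C/C)C/C(C)=C/CC/C(C)=C/C=O | intermediate
13 | (6R,7S,8S)-8-tigloyloxy-7-(trimethylsilyloxy)germacra-1(10)E,4E,11(13)-trien-12,6-olide | C=C1C(=O)O[C@@H]2/C=C(C)/CC/C=C(C)/C[C@H](OC(=O)/C(C)=C/C)[C@@]12O[Si](C)(C)C | intermediate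
14 | (6R,7S,8S)-7-hydroxy-8-tigloyloxygermacra-1(10)E,4E,11(13)-trien-12,6-olide | C=C1C(=O)O[C@@H]2/C=C(C)/CC/C=C(C)/C[C@H](OC(=O)/C(C)=C/C)[C@@]12O | intermediate
15 | (6R,7S,8S,10R)-7,10-dihydroxy-1-oxo-8-tigloyloxygermacra-4E,11(13)-dien-12,6-olide | C=C1C(=O)O[C@@H]2/C=C(C)/CCC(=O)[C@@](O)(C)C[C@H](OC(=O)/C(C)=C/C)[C@@]12O | intermediate
16 | (6R,8S,10R)-13-bromo-10-hydroxy-1-oxo-8-tigloyloxygermacra-4E,7(11)-dien-12,6-olide | BrCC1=C2[C@@H](OC(=O)/C(C)=C/C)C[C@](O)(C)C(=O)CC/C(C)=C/[C@H]2OC1=O | intermediate
17 | (6R,7S,8S,10R)-7,10-epoxy-1-oxo-8-tigloyloxygermacra-4E,11(13)-dien-12,6-olide | C=C1C(=O)O[C@@H]2/C=C(C)/CCC(=O)[C@@]3(C)C[C@H](OC(=O)/C(C)=C/C)[C@@]12O3 | intermediate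
18 | (4R,5R,6R,7S,8S,10R)-4,5:7,10-diepoxy-1-oxo-8-tigloyloxygermacr-11(13)-en-12,6-olide | C=C1C(=O)O[C@@H]2[C@H]3O[C@]3(C)CCC(=O)[C@@]3(C)C[C@H](OC(=O)/C(C)=C/C)[C@@]12O3 | target

## Step count and risks

Total steps: 10. Longest linear sequence: 9 (steps 1, 2, 4–10 from farnesol); step 3 only prepares the peroxide reagent.

Stereocentres: C8 is set in step 4, C6 in step 7, C10 in step 8, C7 in step 9, and C4/C5 in step 10.

The three steps most likely to fail:

**Step 4 (proposed new α-tigloyloxylation).** The unsaturated diacyl peroxide may react sluggishly or acylate the amine catalyst, and the α-acyloxy aldehyde is configurationally fragile. The fallback sets out from 4 and returns at 14; it replaces the new C–O bond formation by a known α-oxyamination, carries a robust oxygen protecting group through the main-route operations and acylates late. Known enantioselective α-oxyamination of 4 (TEMPO, CuCl2 10 mol%, 5-benzyl-2,2,3-trimethylimidazolidin-4-one trifluoroacetate 20 mol% in the enantiomeric form that gives the 2S product, air, acetone, −10 °C) gives (2S,4E,8E)-10-hydroxy-4,8-dimethyl-2-[(2,2,6,6-tetramethylpiperidin-1-yl)oxy]deca-4,8-dienal F1. This is taken through the operations of steps 5, 6 and 7 as written, giving in turn the vinylalumination adduct F2, the keto-enal F3 and the macrocyclic 7-hydroxy-8-(tetramethylpiperidinyloxy) lactone F4. Zn/AcOH (THF/H2O, rt) then cleaves the N–O bond to give 7,8-dihydroxygermacra-1(10),4,11(13)-trien-12,6-olide F5, and tigloyl chloride 5 with DMAP/pyridine (0 °C) acylates only the secondary C8 hydroxyl, the C7 hydroxyl being tertiary, and gives 14.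

**Step 7 (proposed new chromium-mediated reductive macrocyclisation).** Simple 1,4-reduction or dimerisation of the enone, loss of the α'-acyloxy group, or the wrong C6 configuration are possible. The fallback sets out from 7 and returns at 16; it uses a known Nozaki–Hiyama–Kishi macrocyclisation and carries a pre-installed C13 oxygen instead of the C7 hydroxyl. Aldol addition of the lithium enolate of methyl 3-(tert-butyldimethylsilyloxy)propanoate (LiN(iPr)2, THF, −78 °C) to 7 gives the β-hydroxy ester F6, and Dess–Martin oxidation of both carbinols gives the β-keto ester enal F7. Chelation-controlled enol triflation (Tf2O, aq LiOH, toluene, 5 °C) gives the enol triflate with OTf cis to CO2Me F8. NiCl2 (cat.)/CrCl2 coupling of the alkenyl triflate with the enal (DMF/THF, high dilution), with spontaneous lactonisation, gives 13-(tert-butyldimethylsilyloxy)-8-tigloyloxygermacra-1(10),4,7(11)-trien-12,6-olide F9. Ketohydroxylation as in step 8, which the silyl ether tolerates, gives the 10-hydroxy-1-oxo compound F10, and HF·pyridine (THF, 0 °C) gives the 13-hydroxy ketol F11. CBr4/PPh3 (CH2Cl2, 0 °C) converts the primary allylic alcohol into bromide 16, which continues with the Ag2O stage of step 9.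

**Step 9 (transannular SN2' etherification).** A tertiary alcohol must attack a fully substituted butenolide carbon; direct SN2 attack at C13 (seven-membered ether) or elimination may compete, and the Corey–Kim activation of the hindered C7 hydroxyl may be slow. The fallback sets out from 15 and returns at 17 with no allylic halide: Re2O7 (5 mol%, CH2Cl2, rt) effects dehydrative allylic transposition and etherification of the monoallylic diol under thermodynamic control, the perrhenate ester shifting to C13 and the C10 hydroxyl closing the five-membered ether at C7. This fallback makes no new compound (F0).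

## Further compounds

F1 | step 4 | (2S,4E,8E)-10-hydroxy-4,8-dimethyl-2-[(2,2,6,6-tetramethylpiperidin-1-yl)oxy]deca-4,8-dienal | O=C[C@@H](ON1C(C)(C)CCCC1(C)C)C/C(C)=C/CC/C(C)=C/CO
F2 | step 4 | methyl (4S,6E,10E)-3,12-dihydroxy-6,10-dimethyl-2-methylidene-4-[(2,2,6,6-tetramethylpiperidin-1-yl)oxy]dodeca-6,10-dienoate (both C3 epimers) | C=C(C(=O)OC)C(O)[C@@H](ON1C(C)(C)CCCC1(C)C)C/C(C)=C/CC/C(C)=C/CO
F3 | step 4 | methyl (4S,6E,10E)-6,10-dimethyl-2-methylidene-3,12-dioxo-4-[(2,2,6,6-tetramethylpiperidin-1-yl)oxy]dodeca-6,10-dienoate | C=C(C(=O)OC)C(=O)[C@@H](ON1C(C)(C)CCCC1(C)C)C/C(C)=C/CC/C(C)=C/C=O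
F4 | step 4 | (6R,7R,8S)-7-hydroxy-8-[(2,2,6,6-tetramethylpiperidin-1-yl)oxy]germacra-1(10)E,4E,11(13)-trien-12,6-olide (same spatial arrangement as 14; the C7 descriptor changes because the N–O substituent raises the priority of C8) | C=C1C(=O)O[C@@H]2/C=C(C)/CC/C=C(C)/C[C@H](ON3C(C)(C)CCCC3(C)C)[C@@]12O
F5 | step 4 | (6R,7S,8S)-7,8-dihydroxygermacra-1(10)E,4E,11(13)-trien-12,6-olide | C=C1C(=O)O[C@@H]2/C=C(C)/CC/C=C(C)/C[C@H](O)[C@@]12O
F6 | step 7 | methyl (4S,6E,10E)-2-[(tert-butyldimethylsilyloxy)methyl]-3,12-dihydroxy-6,10-dimethyl-4-(tigloyloxy)dodeca-6,10-dienoate (C2/C3 diastereomer mixture) | COC(=O)C(CO[Si](C)(C)C(C)(C)C)C(O)[C@@H](OC(=O)/C(C)=C/C)C/C(C)=C/CC/C(C)=C/CO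
F7 | step 7 | methyl (4S,6E,10E)-2-[(tert-butyldimethylsilyloxy)methyl]-6,10-dimethyl-3,12-dioxo-4-(tigloyloxy)dodeca-6,10-dienoate (C2 epimer mixture) | COC(=O)C(CO[Si](C)(C)C(C)(C)C)C(=O)[C@@H](OC(=O)/C(C)=C/C)C/C(C)=C/CC/C(C)=C/C=O
F8 | step 7 | methyl (2Z,4S,6E,10E)-2-[(tert-butyldimethylsilyloxy)methyl]-6,10-dimethyl-12-oxo-4-(tigloyloxy)-3-(trifluoromethylsulfonyloxy)dodeca-2,6,10-trienoate, OTf cis to CO2Me | COC(=O)/C(CO[Si](C)(C)C(C)(C)C)=C(\OS(=O)(=O)C(F)(F)F)[C@@H](OC(=O)/C(C)=C/C)C/C(C)=C/CC/C(C)=C/C=O
F9 | step 7 | (6R,8S)-13-(tert-butyldimethylsilyloxy)-8-tigloyloxygermacra-1(10)E,4E,7(11)-trien-12,6-olide | CC(C)(C)[Si](C)(C)OCC1=C2[C@@H](OC(=O)/C(C)=C/C)C/C(C)=C/CC/C(C)=C/[C@H]2OC1=O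
F10 | step 7 | (6R,8S,10R)-13-(tert-butyldimethylsilyloxy)-10-hydroxy-1-oxo-8-tigloyloxygermacra-4E,7(11)-dien-12,6-olide | CC(C)(C)[Si](C)(C)OCC1=C2[C@@H](OC(=O)/C(C)=C/C)C[C@](O)(C)C(=O)CC/C(C)=C/[C@H]2OC1=O
F11 | step 7 | (6R,8S,10R)-10,13-dihydroxy-1-oxo-8-tigloyloxygermacra-4E,7(11)-dien-12,6-olide | OCC1=C2[C@@H](OC(=O)/C(C)=C/C)C[C@](O)(C)C(=O)CC/C(C)=C/[C@H]2OC1=O
F0 | step 9 | none | none
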